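Slowness is what we have to work with. In Friday's flask at 20.0 h, target reads 1% and starting material 50%, while the steady feed has delivered 50.0% of the charge.

in all of them: precatalyst 0.01 mol%

| charge | starting material | remark | time |
|---|---|---|---|
| Friday's | 0.13 M (fed, over 40 h) | the very flask that is asked about, followed so far |  |
| Saturday's | 0.087 M (fed, over 40 h) | run made earlier |  |
| flask | 0.13 M (fed, over 40 h) |  | 2.5 d |

- Friday's (time / h: target / %, starting material / %): 3.00: 0, 7; 6.00: 0, 14; 10.0: 0, 28; 12.0: 0, 29; 15.0: 0, 37; 20.0: 1, 50
- Saturday's (time / d: target / %, starting material / %): 0.208: 0, 14; 0.333: 1, 17; 0.500: 5, 34; 0.833: 1, 50; 1.67: 3, 99; 2.50: 4, 92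

(each reading ± 2 percentage points)

* target present at 2.5 d, in percent of the starting material charged
* starting material present at 2.5 d, in percent of the starting material charged

- reactions considered so far: starting material + enzyme -> target + enzyme; precatalyst -> enzyme
- percentages count the whole charge, also what has not yet gone in

We write the balance of starting material, the limiting reagent: after the feed ends, what is missing from the charge counts as converted. In Saturday's run at 2.50 d, that balance gives 8.00% and the target reading gives 4%, each good to 2 percentage points, so we take the mean, 6.00%. Dividing by Saturday's charge gives a reading of 0.690 M⁻¹, the conversion per molar of charge.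

Now the settings, one after the other. At a fixed loading and the same time, a larger charge means proportionally more enzyme per litre. If target forms in step with enzyme and starting material, percentage conversion then rises in proportion to the charge, and by our reckoning Friday's flask at 0.13 M should reach 8.97% at 2.5 d. By the same reckoning, loading acts on enzyme as the charge does, but both runs hold it at 0.01 mol%, so they cannot test it. Both also hold the dosing time at 40 h, so that stays untested too.

The forecast, expecting for Friday's flask “a percentage rate 1.5 times faster”, gave target 9% (5% to 15%) and starting material 91% (84% to 95%).

The flask gives target 13.8% and starting material 86.2%, inside both ranges, with target 1.2 points below the forecast's top. With loading and time held, target has moved by 5 points at 0.101 M of starting material. The flask's conversion per molar of charge is 1.06 M⁻¹, higher than Saturday's reading of 0.690 M⁻¹.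

    starting material + enzyme → target + enzyme, rate k1*[starting material]^3*[enzyme]/(1 + ([starting material]/Kh1)^3) (0.131 M, k = 2470 M⁻³ min⁻¹)
    precatalyst → enzyme (k = 1.35 × 10⁻⁴ min⁻¹)

For a neighbour flask, like this one but with 0.078 M of starting material, less than Saturday's 0.087 M, Saturday's reading of 0.690 M⁻¹ gives 5.38% target at 2.50 d. The computed neighbour gives 4.95%.

(All runs stem from a simulated flask for an exercise, noise included.)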